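**Plan**

- Retrosynthesis: the C6 hydroxyl is taken back to C6–Br and the C4 methylene to a C4 ketone. The pyranone ring is then cut at C2–C3 and at O1–C8a. This gives the C18 methyl ketone (O1, C2, its methyl and the whole side chain) and an acetophenone that holds C3, C4, C4a and C8a, with fluorine on C8a.
- Enabling feature: C2 is a carbinol carbon at ketone oxidation level. A single carbonyl at C4 is both alpha to C3 (enol silane nucleophile) and ortho to C8a (activates C8a–F for SNAr). Ring O1–C2–C3–C4–C4a–C8a is therefore the formal hetero-Diels–Alder adduct of a C=O with a benzo-fused Danishefsky-type diene.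
- Forward: the benzene ring is bought with both methyls, F and Br in place. Ozonolysis of natural phytol gives the ketone, and lithiation/acylation then silylation give the enol silane. A one-pot aldol/SNAr relay joins the chain and closes the pyran ring. The C4 carbonyl is then reduced off and C6–Br is turned into C6–OH last.
- Stereochemistry: 4'R and 8'R come unchanged from natural (7R,11R)-phytol. 2R is set in the key step by the chiral catalyst (Si-face attack on the ketone) and is a plain tertiary ether centre from step 5 on.

Key step: step 4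

Assumption: natural (2E,7R,11R)-phytol and 1-bromo-4-fluoro-2,5-dimethylbenzene are taken as commercial, and the (S,S) series of the catalyst is taken to be the one that directs attack to the Si face of the ketone (if the sense is the reverse, the mirror-image catalyst is used).

**Route**

Step 1
Reactants: 1 natural phytol, (2E,7R,11R)-3,7,11,15-tetramethylhexadec-2-en-1-ol
Product: 3 (6R,10R)-6,10,14-trimethylpentadecan-2-one, via ozonide 2 (not isolated)
Conditions: O3, CH2Cl2, −78 °C; then Me2S, −78 °C to rt
Reagents that add atoms: ozone [O-][O+]=O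
Why: Ozonolysis (Criegee mechanism) with reductive work-up cleaves the only C=C bond and leaves C3 of phytol as the methyl ketone, the two methyl-bearing stereocentres being remote and untouched.

Step 2
Reactants: 4 1-bromo-4-fluoro-2,5-dimethylbenzene
Product: 6 1-(3-bromo-6-fluoro-2,5-dimethylphenyl)ethan-1-one, via aryllithium 5 (not isolated)
Conditions: LiN(i-Pr)2 (LDA), THF, −78 °C; then N-methoxy-N-methylacetamide, −78 to 0 °C; aq. NH4Cl
Reagents that add atoms: N-methoxy-N-methylacetamide CC(=O)N(C)OC
Why: Directed ortho-metalation, in which the amide base removes the most acidic ring hydrogen (ortho to F, meta to Br) without bromine–lithium exchange, followed by single acylation of the aryllithium through the stable tetrahedral chelate of the Weinreb amide.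

Step 3
Reactants: 6 1-(3-bromo-6-fluoro-2,5-dimethylphenyl)ethan-1-one
Product: 7 triethyl{[1-(3-bromo-6-fluoro-2,5-dimethylphenyl)ethenyl]oxy}silane
Conditions: Et3SiOTf, Et3N, CH2Cl2, 0 °C
Reagents that add atoms: triethylsilyl trifluoromethanesulfonate CC[Si](CC)(CC)OS(=O)(=O)C(F)(F)F
Why: Soft enolisation of a methyl aryl ketone with a silyl triflate and an amine base should give the only possible silyl enol ether.

Step 4
Reactants: 7 triethyl{[1-(3-bromo-6-fluoro-2,5-dimethylphenyl)ethenyl]oxy}silane; 3 (6R,10R)-6,10,14-trimethylpentadecan-2-one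
Product: 9 (2R)-6-bromo-2,5,8-trimethyl-2-[(4R,8R)-4,8,12-trimethyltridecyl]-2,3-dihydro-4H-chromen-4-one, via silyl ether aldol adduct 8 (not isolated)
Conditions: (S,S)-IDPi catalyst (chiral BINOL-derived N-triflyl imidodiphosphorimidate Brønsted acid, 1–2 mol%), 3 in slight excess, toluene, −40 °C; then DMF, Bu4N[Ph3SiF2] (TBAT, 20 mol%), −40 to 0 °C; AcOH quench
Reagents that add atoms: none
Why: Proposed new method: the acid is silylated by 7 to a chiral silylium ion pair that O-silylates ketone 3, and the enol silane then adds its CH2 carbon (C3) to the Si face (O > C1' > CH3) of the oxocarbenium carbon C2, so that 2R is set by the confined chiral counteranion alone, the chain stereocentres lying five or more bonds away; catalytic fluoride then takes the Et3Si group off the tertiary oxygen and alkoxide O1 displaces fluoride at C8a by addition–elimination, the C4 carbonyl ortho to C8a holding the charge of the Meisenheimer intermediate and the released fluoride carrying the chain. The closest known reaction types are the silylium-catalysed Mukaiyama aldol addition of silyl ketene acetals to simple methyl ketones under the same class of catalyst (which tells a methyl from a primary alkyl group) and the base-mediated SNAr closure of 2-fluoroaryl beta-hydroxy ketones to chroman-4-ones, the pair being the aromatic counterpart of a Danishefsky-diene hetero-Diels–Alder reaction. The pyranone ring (O1, C2, C3, C4, C4a, C8a) closes in a 6-endo-trig addition–elimination, the C8a=C4a bond of the vinylogous acyl fluoride lying inside the forming ring. The step needs facial selectivity at C2 (the ketone offers a methyl against an unbranched CH2 chain whose first branch is three carbons away, the difference this catalyst class is built to read), site selectivity for C8a–F over C6–Br (only F is ortho to the acyl group and it is the better SNAr leaving group), and ring closure faster than retro-aldol cleavage of the tertiary alkoxide (intramolecular attack at low temperature with only catalytic fluoride, and an acid quench before the product can reopen by E1cB).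

Step 5
Reactants: 9 (2R)-6-bromo-2,5,8-trimethyl-2-[(4R,8R)-4,8,12-trimethyltridecyl]-2,3-dihydro-4H-chromen-4-one
Product: 10 (2R)-6-bromo-2,5,8-trimethyl-2-[(4R,8R)-4,8,12-trimethyltridecyl]-3,4-dihydro-2H-chromene
Conditions: Et3SiH, CF3CO2H, CH2Cl2, 0 °C to rt, dark
Reagents that add atoms: none
Why: Ionic hydrogenation of an ortho-alkoxyaryl ketone, in which protonation, hydride transfer and ionisation give a C4 benzylic cation stabilised by O1 that takes a second hydride, should remove the C4 carbonyl without touching the aryl bromide, the tertiary ether or C2.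

Step 6
Reactants: 10 (2R)-6-bromo-2,5,8-trimethyl-2-[(4R,8R)-4,8,12-trimethyltridecyl]-3,4-dihydro-2H-chromene
Product: 11 beta-tocopherol
Conditions: Pd2(dba)3 (2 mol%), 2-di-tert-butylphosphino-2',4',6'-triisopropylbiphenyl (t-BuXPhos, 8 mol%), KOH, 1,4-dioxane/H2O, 100 °C, argon; then aq. HCl
Reagents that add atoms: potassium hydroxide [K+].[OH-]
Why: Palladium-catalysed hydroxylation of an aryl bromide (oxidative addition of C6–Br to zerovalent palladium, bromide–hydroxide exchange, C–O reductive elimination from the bulky biarylphosphine complex) should place the phenol exactly where the bromine stood, with the C2 ether centre inert to base.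

**Compound list**

1 | natural phytol, (2E,7R,11R)-3,7,11,15-tetramethylhexadec-2-en-1-ol | OC/C=C(\C)CCC[C@H](C)CCC[C@H](C)CCCC(C)C | starting material
2 | ozonide of 1, 3-(hydroxymethyl)-5-methyl-5-[(4R,8R)-4,8,12-trimethyltridecyl]-1,2,4-trioxolane (mixture at the ring carbons) | OCC1OOC(C)(CCC[C@H](C)CCC[C@H](C)CCCC(C)C)O1 | intermediate (not isolated)
3 | (6R,10R)-6,10,14-trimethylpentadecan-2-one | CC(=O)CCC[C@H](C)CCC[C@H](C)CCCC(C)C | intermediate
4 | 1-bromo-4-fluoro-2,5-dimethylbenzene | Cc1cc(Br)c(C)cc1F | starting material
5 | (3-bromo-6-fluoro-2,5-dimethylphenyl)lithium | [Li]c1c(F)c(C)cc(Br)c1C | intermediate (not isolated)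
6 | 1-(3-bromo-6-fluoro-2,5-dimethylphenyl)ethan-1-one | CC(=O)c1c(F)c(C)cc(Br)c1C | intermediate
7 | triethyl{[1-(3-bromo-6-fluoro-2,5-dimethylphenyl)ethenyl]oxy}silane | C=C(O[Si](CC)(CC)CC)c1c(F)c(C)cc(Br)c1C | intermediate
8 | (3R,7R,11R)-1-(3-bromo-6-fluoro-2,5-dimethylphenyl)-3,7,11,15-tetramethyl-3-[(triethylsilyl)oxy]hexadecan-1-one | CC[Si](CC)(CC)O[C@](C)(CCC[C@H](C)CCC[C@H](C)CCCC(C)C)CC(=O)c1c(F)c(C)cc(Br)c1C | intermediate (not isolated)
9 | (2R)-6-bromo-2,5,8-trimethyl-2-[(4R,8R)-4,8,12-trimethyltridecyl]-2,3-dihydro-4H-chromen-4-one | Cc1cc(Br)c(C)c2c1O[C@](C)(CCC[C@H](C)CCC[C@H](C)CCCC(C)C)CC2=O | intermediate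
10 | (2R)-6-bromo-2,5,8-trimethyl-2-[(4R,8R)-4,8,12-trimethyltridecyl]-3,4-dihydro-2H-chromene | Cc1cc(Br)c(C)c2c1O[C@](C)(CCC[C@H](C)CCC[C@H](C)CCCC(C)C)CC2 | intermediate
11 | beta-tocopherol, (2R)-2,5,8-trimethyl-2-[(4R,8R)-4,8,12-trimethyltridecyl]-3,4-dihydro-2H-chromen-6-ol | Cc1cc(O)c(C)c2c1O[C@](C)(CCC[C@H](C)CCC[C@H](C)CCCC(C)C)CC2 | target

**Step count and risks**

Total steps: 6. Longest linear sequence: 5 steps (4 to 11 through steps 2, 3, 4, 5 and 6); the phytol branch has 4.

Step 4 (highest risk). Four processes could erode or prevent the 2R centre: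
- the catalyst pocket may not tell the methyl group from the C1' methylene well enough, giving poor facial selectivity;
- silyl transfer from 7 to ketone 3 may lead to crossed aldol products;
- the freed tertiary alkoxide may fragment by retro-aldol faster than it closes the ring;
- the chromanone may reopen by E1cB under the basic fluoride.

The fallback uses known chemistry and takes the C2 centre from a Sharpless epoxidation. It sets out from natural phytol 1 and uses aryllithium 5. Ti(OiPr)4, D-(−)-diethyl tartrate and t-BuOOH (CH2Cl2, 4 Å sieves, −20 °C) should give (2R,3R)-2,3-epoxyphytol F1. NaAlH2(OCH2CH2OMe)2 (Red-Al) should open it at C2 to (3R,7R,11R)-3,7,11,15-tetramethylhexadecane-1,3-diol F2. TsCl in pyridine should give the primary monotosylate (3R,7R,11R)-3-hydroxy-3,7,11,15-tetramethylhexadecyl 4-methylbenzenesulfonate F3, which KOt-Bu in THF should close to (2R)-2-methyl-2-[(4R,8R)-4,8,12-trimethyltridecyl]oxetane F4. Aryllithium 5 with BF3·OEt2 at −78 °C should open the oxetane at its CH2–O carbon to the tertiary alcohol (3R,7R,11R)-1-(3-bromo-6-fluoro-2,5-dimethylphenyl)-3,7,11,15-tetramethylhexadecan-3-ol F5. KOt-Bu in DMSO at about 80 °C should then close O1–C8a by intramolecular SNAr. The route is rejoined at 10, and steps 1, 3, 4 and 5 are not needed.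

Step 6. Hydrodebromination or diaryl ether formation may compete at the hindered, electron-rich C6–Br, and the phenolate product may be oxidised under hot alkaline conditions. The fallback sets out from 10. Miyaura borylation (bis(pinacolato)diboron, PdCl2(dppf), KOAc, 1,4-dioxane, 90 °C) should give 4,4,5,5-tetramethyl-2-{(2R)-2,5,8-trimethyl-2-[(4R,8R)-4,8,12-trimethyltridecyl]-3,4-dihydro-2H-chromen-6-yl}-1,3,2-dioxaborolane F6. Mild oxidation of the C–B bond (NaBO3·4H2O, THF/H2O, rt) should give 11 near neutral pH.

Step 5. The C4 cation may form slowly because of peri strain from the C5 methyl and the para bromine, so that reduction stalls at the C4 alcohol or the 2H-chromene. Strong acid may also ionise the tertiary C2–O1 bond, and light-induced electrocyclic opening of a chromene by-product would scramble C2. The fallback sets out from 9. Condensation with 4-methylbenzenesulfonohydrazide (EtOH, cat. AcOH, reflux) should give N'-{(2R)-6-bromo-2,5,8-trimethyl-2-[(4R,8R)-4,8,12-trimethyltridecyl]-2,3-dihydro-4H-chromen-4-ylidene}-4-methylbenzenesulfonohydrazide F7. A Caglioti-type reduction with catecholborane followed by NaOAc·3H2O (hydride to C=N, then loss of sulfinate and N2) should give 10 without any cationic intermediate.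

**Further compounds**

F1 | step 4 | (2R,3R)-2,3-epoxyphytol, {(2R,3R)-3-methyl-3-[(4R,8R)-4,8,12-trimethyltridecyl]oxiran-2-yl}methanol | OC[C@H]1O[C@]1(C)CCC[C@H](C)CCC[C@H](C)CCCC(C)C
F2 | step 4 | (3R,7R,11R)-3,7,11,15-tetramethylhexadecane-1,3-diol | OCC[C@](C)(O)CCC[C@H](C)CCC[C@H](C)CCCC(C)C
F3 | step 4 | (3R,7R,11R)-3-hydroxy-3,7,11,15-tetramethylhexadecyl 4-methylbenzenesulfonate | Cc1ccc(cc1)S(=O)(=O)OCC[C@](C)(O)CCC[C@H](C)CCC[C@H](C)CCCC(C)C
F4 | step 4 | (2R)-2-methyl-2-[(4R,8R)-4,8,12-trimethyltridecyl]oxetane | C[C@@]1(CCC[C@H](C)CCC[C@H](C)CCCC(C)C)CCO1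
F5 | step 4 | (3R,7R,11R)-1-(3-bromo-6-fluoro-2,5-dimethylphenyl)-3,7,11,15-tetramethylhexadecan-3-ol | Cc1cc(Br)c(C)c(CC[C@](C)(O)CCC[C@H](C)CCC[C@H](C)CCCC(C)C)c1F
F6 | step 6 | 4,4,5,5-tetramethyl-2-{(2R)-2,5,8-trimethyl-2-[(4R,8R)-4,8,12-trimethyltridecyl]-3,4-dihydro-2H-chromen-6-yl}-1,3,2-dioxaborolane | Cc1cc(B3OC(C)(C)C(C)(C)O3)c(C)c2c1O[C@](C)(CCC[C@H](C)CCC[C@H](C)CCCC(C)C)CC2
F7 | step 5 | N'-{(2R)-6-bromo-2,5,8-trimethyl-2-[(4R,8R)-4,8,12-trimethyltridecyl]-2,3-dihydro-4H-chromen-4-ylidene}-4-methylbenzenesulfonohydrazide | Cc1cc(Br)c(C)c2c1O[C@](C)(CCC[C@H](C)CCC[C@H](C)CCCC(C)C)CC2=NNS(=O)(=O)c1ccc(C)cc1
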